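**Retrosynthetic overview**
1. Target 24 ← O8–MOM cleavage ← double angeloylation of diol 18 with two equivalents of angelic acid; O8 stays masked so only O7 and O9 are acylated.
2. 18 ← conjugate methyl addition (sets C3) to bicyclo[3.1.1]heptenone 17.
3. 17 ← key ring contraction: semipinacol 1,2-shift of C10 from C1 to C11 in the 1-silyloxy-2-endo-iodonorbornene 15, which makes the cyclobutane and unveils the C1 ketone.
4. 15 ← intramolecular Diels–Alder of silyloxycyclopentadiene 14 (norbornene and seven-membered ring in one step) ← cyclopentenone 13 ← aldol/methylation of cyclopent-2-enone with aldehyde 10.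
5. 10 ← syn-alkoxyallylboration of iodo-enal 3 (sets C7, C8) ← hydroxypivaldehyde. Ring order: five-membered ring (bought) → seven-membered ring + norbornene → cyclobutane/six-membered ketone ring.

Assumption: atoms carry longipinane labels throughout, also in acyclic precursors (C1 ketone carbon, C2, C3 methyl-bearing CH, C4, C5, C6 the CMe2 carbon, C7–C9 oxygenated carbons, C10 methyl-bearing quaternary carbon, C11; bonds C4–C10 and C5–C11 close the cyclobutane; methyls C12/C13 on C6, C14 on C10, C15 on C3).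
Assumption: 1 is used as the monomer (the commercial dimer dissociates in warm THF).

**Step 1**
Reactants: 1 3-hydroxy-2,2-dimethylpropanal
Product: 2 (3E)-4-iodo-2,2-dimethylbut-3-en-1-ol
Conditions: CrCl2 (6 equiv), CHI3 (2 equiv), THF, 0 °C to rt
Reagents that add atoms: iodoform, IC(I)I
Why: Takai–Utimoto iodo-olefination: the gem-dichromium reagent from CHI3 adds to the non-enolisable aldehyde and eliminates to the (E)-iodoalkene, and the neopentyl hydroxyl is tolerated.

**Step 2**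
Reactants: 2 (3E)-4-iodo-2,2-dimethylbut-3-en-1-ol
Product: 3 (3E)-4-iodo-2,2-dimethylbut-3-enal
Conditions: Dess–Martin periodinane, NaHCO3, CH2Cl2, 0 °C to rt
Reagents that add atoms: none
Why: Dess–Martin oxidation of a primary neopentyl alcohol stops at the non-enolisable aldehyde and leaves the vinyl iodide untouched.

**Step 3**
Reactants: 3 (3E)-4-iodo-2,2-dimethylbut-3-enal; 4 3-(methoxymethoxy)prop-1-ene
Product: 7 (3S,4S,6E)-7-iodo-3-(methoxymethoxy)-5,5-dimethylhepta-1,6-dien-4-ol, via allylborane 5 (not isolated), via borinate ester 6 (not isolated)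
Conditions: 4, s-BuLi, THF, −78 °C; (+)-Ipc2BOMe; BF3·OEt2; then 3, −78 °C; NaOH, H2O2, 0 °C to rt
Reagents that add atoms: none
Why: Brown (Z)-γ-alkoxyallylboration: the chair-like transition state turns the (Z)-alkoxyallyl geometry into the syn C7/C8 pair, and the isopinocampheyl groups from (−)-α-pinene direct attack to the re face of the aldehyde (C7 and C8 as in the target).

**Step 4**
Reactants: 7 (3S,4S,6E)-7-iodo-3-(methoxymethoxy)-5,5-dimethylhepta-1,6-dien-4-ol
Product: 8 tert-butyl{[(3S,4S,6E)-7-iodo-3-(methoxymethoxy)-5,5-dimethylhepta-1,6-dien-4-yl]oxy}dimethylsilane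
Conditions: TBSOTf, 2,6-lutidine, CH2Cl2, −78 to 0 °C
Reagents that add atoms: tert-butyldimethylsilyl triflate, CC(C)(C)[Si](C)(C)OS(=O)(=O)C(F)(F)F
Why: Silyl ether formation with the triflate copes with the hindered neopentyl carbinol, and the MOM acetal survives the buffered conditions.

**Step 5**
Reactants: 8 tert-butyl{[(3S,4S,6E)-7-iodo-3-(methoxymethoxy)-5,5-dimethylhepta-1,6-dien-4-yl]oxy}dimethylsilane
Product: 10 (2R,3S,5E)-3-[(tert-butyldimethylsilyl)oxy]-6-iodo-2-(methoxymethoxy)-4,4-dimethylhex-5-enal, via diol 9 (not isolated)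
Conditions: OsO4 (2 mol %), NaIO4, 2,6-lutidine, dioxane–H2O (3:1), rt
Reagents that add atoms: NaIO4, [Na+].[O-]I(=O)(=O)=O
Why: Lemieux–Johnson oxidation: OsO4 dihydroxylates the electron-richer terminal alkene much faster than the electron-poor neopentyl (E)-iodoalkene, and NaIO4 cleaves the diol to the C9 aldehyde without touching C8.

**Step 6**
Reactants: 10 (2R,3S,5E)-3-[(tert-butyldimethylsilyl)oxy]-6-iodo-2-(methoxymethoxy)-4,4-dimethylhex-5-enal; 11 cyclopent-2-en-1-one
Product: 13 (5S)-5-[(1S,2S,3S,5E)-3-[(tert-butyldimethylsilyl)oxy]-1-hydroxy-6-iodo-2-(methoxymethoxy)-4,4-dimethylhex-5-en-1-yl]-5-methylcyclopent-2-en-1-one, via lithium aldolate 12 (not isolated)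
Conditions: 11, LiN(i-Pr)2, THF, −78 °C; 10; then LiN(i-Pr)2 (1.3 equiv), −78 to −40 °C; MeI, DMPU, −40 °C; aq. NH4Cl
Reagents that add atoms: iodomethane, CI
Why: Aldol addition then Fráter–Seebach-type alkylation: the kinetic α′-lithium enolate adds in the Felkin–Anh sense (anti to the α-OMOM group, setting C9), and the chelated aldolate dianion is methylated at C10 on the face away from the C9 side chain, so the methyl ends up anti to the C9 oxygen.

**Step 7**
Reactants: 13 (5S)-5-[(1S,2S,3S,5E)-3-[(tert-butyldimethylsilyl)oxy]-1-hydroxy-6-iodo-2-(methoxymethoxy)-4,4-dimethylhex-5-en-1-yl]-5-methylcyclopent-2-en-1-one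
Product: 15 (1S,2S,3S,4R,5S,7R,8R,9R)-3,5,9-tris[(tert-butyldimethylsilyl)oxy]-8-iodo-4-(methoxymethoxy)-2,6,6-trimethyltricyclo[5.4.0.0^2,9]undec-10-ene, via silyloxy diene 14 (not isolated)
Conditions: TBSOTf (2.5 equiv), Et3N, CH2Cl2, 0 °C to rt; then toluene (0.01 M), BHT, 140 °C, sealed tube
Reagents that add atoms: tert-butyldimethylsilyl triflate, CC(C)(C)[Si](C)(C)OS(=O)(=O)C(F)(F)F
Why: Soft enolisation gives the 1-silyloxy-5,5-disubstituted cyclopentadiene (no 1,5-hydrogen shift possible), and its intramolecular Diels–Alder reaction through the C10 tether forms C4–C5 and C1–C11; the tether fixes the diene face and C6 exo, the (E)-alkene puts iodine endo, and C5 bonds to the unhindered terminus C4 rather than the silyloxy-bearing C1.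

**Step 8**
Reactants: 15 (1S,2S,3S,4R,5S,7R,8R,9R)-3,5,9-tris[(tert-butyldimethylsilyl)oxy]-8-iodo-4-(methoxymethoxy)-2,6,6-trimethyltricyclo[5.4.0.0^2,9]undec-10-ene
Product: 17 (4S,5S,7S,8R,9S,10R,11R)-7,9-dihydroxy-8-(methoxymethoxy)-15-norlongipin-2-en-1-one, via iodo triol alkoxide 16 (not isolated)
Conditions: TBAF (5 equiv), THF, 0 to 50 °C; aq. NH4Cl
Reagents that add atoms: none
Why: Proposed new method: fluoride frees the bridgehead C1 alkoxide, whose C1–C10 bond is antiperiplanar to the endo C11–I bond while there is no antiperiplanar hydrogen and the backside of C11 is closed to external nucleophiles, so the oxyanion drives a stereospecific semipinacol 1,2-shift of C10 from C1 to C11 with loss of iodide (retention at C10, inversion at C11), contracting the five-membered ring to the cyclobutane and releasing the conjugated C1 ketone; the extra strain of the bicyclo[3.1.1]heptene over the norbornene is outweighed by C=O and iodide formation; the closest known reaction types are the Tiffeneau-type halohydrin (semipinacol) rearrangement and the quasi-Favorskii ring contraction, neither shown for a norbornane to bicyclo[3.1.1]heptane contraction; the same fluoride removes the C7 and C9 silyl groups.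

**Step 9**
Reactants: 17 (4S,5S,7S,8R,9S,10R,11R)-7,9-dihydroxy-8-(methoxymethoxy)-15-norlongipin-2-en-1-one
Product: 18 (3R,4S,5S,7S,8R,9S,10R,11R)-7,9-dihydroxy-8-(methoxymethoxy)longipinan-1-one
Conditions: Me2CuLi (5 equiv, from MeLi and CuI), Et2O–THF, −40 to 0 °C; aq. NH4Cl
Reagents that add atoms: Me2CuLi, [Li+].C[Cu-]C
Why: Gilman cuprate 1,4-addition: methyl adds to C3 from the face anti to the methyl-bearing C10 bridge, the usual course for bicyclo[3.1.1]hept-3-en-2-ones, giving the C3 methyl syn to C5 (3R).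

**Step 10**
Reactants: 18 (3R,4S,5S,7S,8R,9S,10R,11R)-7,9-dihydroxy-8-(methoxymethoxy)longipinan-1-one; 19 (2Z)-2-methylbut-2-enoic acid (angelic acid)
Product: 22 (3R,4S,5S,7S,8R,9S,10R,11R)-8-(methoxymethoxy)-1-oxolongipinane-7,9-diyl bis[(2Z)-2-methylbut-2-enoate], via mixed anhydride 20 (not isolated), via mono-angelate 21 (not isolated)
Conditions: 19 (2.6 equiv), 2,4,6-trichlorobenzoyl chloride (2.6 equiv), Et3N (3 equiv), toluene, rt; then 18, toluene, 80 °C
Reagents that add atoms: angelic acid (second equivalent of 19), C/C=C(/C)C(=O)O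
Why: Yamaguchi esterification: two molecules of 19 are consumed, one per hydroxyl; the preformed mixed anhydride acylates the C7 hydroxyl and then the more hindered C9 hydroxyl without Z to E isomerisation of the angelate, while O8 stays masked as the MOM ether.

**Step 11**
Reactants: 22 (3R,4S,5S,7S,8R,9S,10R,11R)-8-(methoxymethoxy)-1-oxolongipinane-7,9-diyl bis[(2Z)-2-methylbut-2-enoate]
Product: 24 (3R,4S,5S,7S,8R,9S,10R,11R)-8-hydroxy-1-oxolongipinane-7,9-diyl bis[(2Z)-2-methylbut-2-enoate], via dimethylborinate 23 (not isolated)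
Conditions: Me2BBr, CH2Cl2, −78 °C; then aq. NaHCO3
Reagents that add atoms: none
Why: Lewis-acid cleavage of the MOM acetal with Me2BBr at low temperature, then hydrolysis of the borinate, frees O8–H without acyl migration, ester cleavage or angelate isomerisation.

**Compound list**
1 | 3-hydroxy-2,2-dimethylpropanal | OCC(C)(C)C=O | starting material
2 | (3E)-4-iodo-2,2-dimethylbut-3-en-1-ol | OCC(C)(C)/C=C/I | intermediate
3 | (3E)-4-iodo-2,2-dimethylbut-3-enal | O=CC(C)(C)/C=C/I | intermediate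
4 | 3-(methoxymethoxy)prop-1-ene | C=CCOCOC | starting material
5 | allylborane: [(2Z)-3-(methoxymethoxy)prop-2-en-1-yl]bis(isopinocampheyl)borane, isopinocampheyl groups from (−)-α-pinene (not isolated) | COCO/C=C\CB([C@H]1C[C@H]2C[C@@H]([C@@H]1C)C2(C)C)[C@H]1C[C@H]2C[C@@H]([C@@H]1C)C2(C)C | intermediate
6 | borinate ester: bis(isopinocampheyl)borinic ester of alcohol 7 (not isolated) | B(O[C@@H](C(C)(C)/C=C/I)[C@@H](OCOC)C=C)([C@H]1C[C@H]2C[C@@H]([C@@H]1C)C2(C)C)[C@H]1C[C@H]2C[C@@H]([C@@H]1C)C2(C)C | intermediate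
7 | (3S,4S,6E)-7-iodo-3-(methoxymethoxy)-5,5-dimethylhepta-1,6-dien-4-ol | O[C@@H](C(C)(C)/C=C/I)[C@@H](OCOC)C=C | intermediate
8 | tert-butyl{[(3S,4S,6E)-7-iodo-3-(methoxymethoxy)-5,5-dimethylhepta-1,6-dien-4-yl]oxy}dimethylsilane | CC(C)(C)[Si](C)(C)O[C@@H](C(C)(C)/C=C/I)[C@@H](OCOC)C=C | intermediate
9 | diol: (2RS,3S,4S,6E)-4-[(tert-butyldimethylsilyl)oxy]-7-iodo-3-(methoxymethoxy)-5,5-dimethylhept-6-ene-1,2-diol (not isolated) | CC(C)(C)[Si](C)(C)O[C@@H](C(C)(C)/C=C/I)[C@@H](OCOC)C(O)CO | intermediate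
10 | (2R,3S,5E)-3-[(tert-butyldimethylsilyl)oxy]-6-iodo-2-(methoxymethoxy)-4,4-dimethylhex-5-enal | CC(C)(C)[Si](C)(C)O[C@@H](C(C)(C)/C=C/I)[C@@H](OCOC)C=O | intermediate
11 | cyclopent-2-en-1-one | O=C1C=CCC1 | starting material
12 | lithium aldolate (shown as the alcohol): (5RS)-5-[(1S,2S,3S,5E)-3-[(tert-butyldimethylsilyl)oxy]-1-hydroxy-6-iodo-2-(methoxymethoxy)-4,4-dimethylhex-5-en-1-yl]cyclopent-2-en-1-one (not isolated) | CC(C)(C)[Si](C)(C)O[C@@H](C(C)(C)/C=C/I)[C@@H](OCOC)[C@@H](O)C1CC=CC1=O | intermediate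
13 | (5S)-5-[(1S,2S,3S,5E)-3-[(tert-butyldimethylsilyl)oxy]-1-hydroxy-6-iodo-2-(methoxymethoxy)-4,4-dimethylhex-5-en-1-yl]-5-methylcyclopent-2-en-1-one | CC(C)(C)[Si](C)(C)O[C@@H](C(C)(C)/C=C/I)[C@@H](OCOC)[C@@H](O)[C@]1(C)CC=CC1=O | intermediate
14 | silyloxy diene: (5S)-1-[(tert-butyldimethylsilyl)oxy]-5-[(1S,2R,3S,5E)-1,3-bis[(tert-butyldimethylsilyl)oxy]-6-iodo-2-(methoxymethoxy)-4,4-dimethylhex-5-en-1-yl]-5-methylcyclopenta-1,3-diene (not isolated) | CC(C)(C)[Si](C)(C)O[C@@H](C(C)(C)/C=C/I)[C@@H](OCOC)[C@@H](O[Si](C)(C)C(C)(C)C)[C@]1(C)C=CC=C1O[Si](C)(C)C(C)(C)C | intermediate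
15 | (1S,2S,3S,4R,5S,7R,8R,9R)-3,5,9-tris[(tert-butyldimethylsilyl)oxy]-8-iodo-4-(methoxymethoxy)-2,6,6-trimethyltricyclo[5.4.0.0^2,9]undec-10-ene (norbornene with C1–C10 bonded, endo iodide on C11, silyloxy on bridgehead C1) | CC(C)(C)[Si](C)(C)O[C@@H]1[C@@H](OCOC)[C@@H](O[Si](C)(C)C(C)(C)C)[C@]2(C)[C@@H]3[C@@H]([C@@H](I)[C@@]2(O[Si](C)(C)C(C)(C)C)C=C3)C1(C)C | intermediate
16 | iodo triol alkoxide (shown as the triol): 15 with all three silyl groups removed (not isolated) | O[C@@H]1[C@@H](OCOC)[C@@H](O)[C@]2(C)[C@@H]3[C@@H]([C@@H](I)[C@@]2(O)C=C3)C1(C)C | intermediate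
17 | (4S,5S,7S,8R,9S,10R,11R)-7,9-dihydroxy-8-(methoxymethoxy)-15-norlongipin-2-en-1-one | O[C@@H]1[C@@H](OCOC)[C@@H](O)[C@]2(C)[C@@H]3[C@@H]([C@H]2C(=O)C=C3)C1(C)C | intermediate
18 | (3R,4S,5S,7S,8R,9S,10R,11R)-7,9-dihydroxy-8-(methoxymethoxy)longipinan-1-one | O[C@@H]1[C@@H](OCOC)[C@@H](O)[C@]2(C)[C@@H]3[C@@H]([C@H]2C(=O)C[C@H]3C)C1(C)C | intermediate
19 | (2Z)-2-methylbut-2-enoic acid (angelic acid) | C/C=C(/C)C(=O)O | starting material
20 | mixed anhydride: (2Z)-2-methylbut-2-enoic 2,4,6-trichlorobenzoic anhydride (not isolated) | C/C=C(/C)C(=O)OC(=O)c1c(Cl)cc(Cl)cc1Cl | intermediate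
21 | mono-angelate: (3R,4S,5S,7S,8S,9S,10R,11R)-9-hydroxy-8-(methoxymethoxy)-1-oxolongipinan-7-yl (2Z)-2-methylbut-2-enoate (not isolated) | C/C=C(/C)C(=O)O[C@@H]1[C@@H](OCOC)[C@@H](O)[C@]2(C)[C@@H]3[C@@H]([C@H]2C(=O)C[C@H]3C)C1(C)C | intermediate
22 | (3R,4S,5S,7S,8R,9S,10R,11R)-8-(methoxymethoxy)-1-oxolongipinane-7,9-diyl bis[(2Z)-2-methylbut-2-enoate] | C/C=C(/C)C(=O)O[C@@H]1[C@@H](OCOC)[C@@H](OC(=O)/C(C)=C\C)[C@]2(C)[C@@H]3[C@@H]([C@H]2C(=O)C[C@H]3C)C1(C)C | intermediate
23 | dimethylborinate: O8-dimethylboryl derivative of 24 (not isolated) | C/C=C(/C)C(=O)O[C@@H]1[C@@H](OB(C)C)[C@@H](OC(=O)/C(C)=C\C)[C@]2(C)[C@@H]3[C@@H]([C@H]2C(=O)C[C@H]3C)C1(C)C | intermediate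
24 | (3R,4S,5S,7S,8R,9S,10R,11R)-8-hydroxy-1-oxolongipinane-7,9-diyl bis[(2Z)-2-methylbut-2-enoate] | C/C=C(/C)C(=O)O[C@@H]1[C@@H](O)[C@@H](OC(=O)/C(C)=C\C)[C@]2(C)[C@@H]3[C@@H]([C@H]2C(=O)C[C@H]3C)C1(C)C | target

**Total step count:** 11. **Longest linear sequence:** 11 steps (1 → 24); 4, 11 and 19 are bought.

**Three steps most likely to fail**

Step 7 (intramolecular Diels–Alder of an unactivated iodoalkene; rate and C4-versus-C1 regiochemistry are unproven). The fallback sets out from 13 and comes back at 17. The vinyl iodide is converted with retention into the pinacol vinylboronate F1 (B2pin2, PdCl2(dppf), KOPh, toluene, 50 °C). This is a more reactive dienophile whose β-carbon C5 is electronically matched with the nucleophilic diene terminus C4. Silylation as in step 7 (TBSOTf, Et3N) gives the silyloxy diene boronate F2, which is not isolated and cyclises in toluene at 110 °C to the endo-boronate adduct F3. Oxidation with NaBO3·4H2O (retention) gives the endo alcohol F4, and MsCl/Et3N gives the endo mesylate F5. F5 is taken through the step 8 conditions (TBAF, THF): desilylation gives the mesyloxy triol F6 as its alkoxide, which is not isolated, and the mesylate replaces iodide as the leaving group in the 1,2-shift to give 17.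

Step 8 (the new ring contraction; the alkoxide may fail to expel iodide, or desilylation may stall). The fallback sets out from 13, passes through F1, F2 and F3 made as described above, and comes back at 17 using only known reactions. Stereoretentive amination of the boronic ester (MeONH2, n-BuLi, THF, −78 to 60 °C) gives the endo amine F7. TBAF removes the three silyl groups to give the amino triol F8. NaNO2 in aqueous AcOH at 0 °C then effects a Tiffeneau–Demjanov-type semipinacol deamination: the endo diazonium ion loses N2 with anti migration of C10, driven by the bridgehead hydroxyl, to give 17.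

Step 10 (double acylation of two neopentyl secondary alcohols with an acid prone to Z to E isomerisation). The fallback sets out from 18 and comes back at 22. Both hydroxyls are esterified with 2-[bis(2,2,2-trifluoroethoxy)phosphoryl]propanoic acid (2.5 equiv, DCC, DMAP, CH2Cl2) to give the bis-phosphonate F9. A double Still–Gennari olefination with acetaldehyde (excess, KN(SiMe3)2, 18-crown-6, THF, −78 °C) then builds both (Z)-2-methylbut-2-enoates on the ester, giving 22.

**Further compounds**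
F1 | step 7 | vinylboronate: 13 with iodine replaced by 4,4,5,5-tetramethyl-1,3,2-dioxaborolan-2-yl (E alkene kept) | CC(C)(C)[Si](C)(C)O[C@@H](C(C)(C)/C=C/B1OC(C)(C)C(C)(C)O1)[C@@H](OCOC)[C@@H](O)[C@]1(C)CC=CC1=O
F2 | step 7 | silyloxy diene boronate: 14 with iodine replaced by 4,4,5,5-tetramethyl-1,3,2-dioxaborolan-2-yl (not isolated) | CC(C)(C)[Si](C)(C)O[C@@H](C(C)(C)/C=C/B1OC(C)(C)C(C)(C)O1)[C@@H](OCOC)[C@@H](O[Si](C)(C)C(C)(C)C)[C@]1(C)C=CC=C1O[Si](C)(C)C(C)(C)C
F3 | step 7 | endo-boronate adduct: 15 with the endo iodine on C11 replaced by 4,4,5,5-tetramethyl-1,3,2-dioxaborolan-2-yl | CC(C)(C)[Si](C)(C)O[C@@H]1[C@@H](OCOC)[C@@H](O[Si](C)(C)C(C)(C)C)[C@]2(C)[C@@H]3[C@@H]([C@@H](B4OC(C)(C)C(C)(C)O4)[C@@]2(O[Si](C)(C)C(C)(C)C)C=C3)C1(C)C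
F4 | step 7 | endo alcohol: 15 with the endo iodine on C11 replaced by hydroxyl | CC(C)(C)[Si](C)(C)O[C@@H]1[C@@H](OCOC)[C@@H](O[Si](C)(C)C(C)(C)C)[C@]2(C)[C@@H]3[C@@H]([C@@H](O)[C@@]2(O[Si](C)(C)C(C)(C)C)C=C3)C1(C)C
F5 | step 7 | endo mesylate: 15 with the endo iodine on C11 replaced by methanesulfonyloxy | CC(C)(C)[Si](C)(C)O[C@@H]1[C@@H](OCOC)[C@@H](O[Si](C)(C)C(C)(C)C)[C@]2(C)[C@@H]3[C@@H]([C@@H](OS(C)(=O)=O)[C@@]2(O[Si](C)(C)C(C)(C)C)C=C3)C1(C)C
F6 | step 7 | mesyloxy triol (shown as the triol): F5 with all three silyl groups removed (not isolated) | O[C@@H]1[C@@H](OCOC)[C@@H](O)[C@]2(C)[C@@H]3[C@@H]([C@@H](OS(C)(=O)=O)[C@@]2(O)C=C3)C1(C)C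
F7 | step 8 | endo amine: 15 with the endo iodine on C11 replaced by NH2 | CC(C)(C)[Si](C)(C)O[C@@H]1[C@@H](OCOC)[C@@H](O[Si](C)(C)C(C)(C)C)[C@]2(C)[C@@H]3[C@@H]([C@@H](N)[C@@]2(O[Si](C)(C)C(C)(C)C)C=C3)C1(C)C
F8 | step 8 | amino triol: F7 with all three silyl groups removed (free bridgehead C1–OH) | O[C@@H]1[C@@H](OCOC)[C@@H](O)[C@]2(C)[C@@H]3[C@@H]([C@@H](N)[C@@]2(O)C=C3)C1(C)C
F9 | step 10 | bis-phosphonate: (3R,4S,5S,7S,8R,9S,10R,11R)-8-(methoxymethoxy)-1-oxolongipinane-7,9-diyl bis{2-[bis(2,2,2-trifluoroethoxy)phosphoryl]propanoate} (phosphonate α-carbons unspecified) | CC(C(=O)O[C@@H]1[C@@H](OCOC)[C@@H](OC(=O)C(C)P(=O)(OCC(F)(F)F)OCC(F)(F)F)[C@]2(C)[C@@H]3[C@@H]([C@H]2C(=O)C[C@H]3C)C1(C)C)P(=O)(OCC(F)(F)F)OCC(F)(F)F
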